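## Structural features

The target joins a 5-hydroxy-3,6,8-trimethoxyflavone with a 3,4,5-trimethoxyphenyl ring B to a 7-methoxycoumarin through a 3-methylbut-3-ene chain: flavone O7 is bonded to C2' of the chain, and C1', which carries a free hydroxyl, is bonded to coumarin C8. The only two stereocentres are adjacent, C1' (S, benzylic carbinol) and C2' (R, allylic and aryloxy-bearing), with the two oxygens anti. The C1' carbinol ionizes easily under acid because of its two ortho oxygens and, as an alkoxide, can displace the neighbouring aryloxide; the allylic C2'–O bond, the isopropenyl group and the base-sensitive coumarin lactone set further limits. The real difficulty is the C7–O–C2' ether: the flavone oxygen lies between the 6- and 8-methoxy groups and its carbon partner is secondary, allylic and β-oxygenated, so a late SN2, Mitsunobu or SNAr etherification would be slow and would put C2' at risk. Ring A (C4a, C5, C6, C7, C8, C8a) is fully substituted and carries oxygen on every carbon except C4a. The key step uses exactly this pattern: C5 to C8 with their four oxygens correspond to the four carbons of a squaric ester, and the C4a=C8a bond corresponds to the C5=C6 enol-ether double bond of a 2-aryl-3-methoxy-4H-pyran-4-one, the future ring C. Ring A can therefore be grown around an ether that was made beforehand at an unhindered sp2 carbon.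

## Logic of the disconnections

24 back to 23 and 22. The Si–O bond at O1' and the O8–CH3 bond are cut. The silyl group is needed because a free C1' hydroxyl would add to the ketene of the key step, and O8 is the former ketene oxygen and can only arrive as a free phenol. This leads back to a hydroquinone that the key step delivers directly. The forward demands are a methylation that distinguishes the free 8-hydroxyl from the chelated 5-hydroxyl, and a desilylation that never generates a C1' alkoxide.

22 back to 19. The C8–C8a bond is cut and the aromatization is undone, so ring A reverts to a four-membered ring attached to pyranone C5. All four oxygenated carbons of ring A then come from one C4 unit that already carries the hindered ether. The flavone is simplified to a monocyclic pyranone plus a cyclobutenone. The forward step needs outward rotation of the carbinol hydroxyl, closure onto pyranone C6, and a side chain that tolerates 110 °C.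

19 back to 11 and 17 (through 18). The C–C bond between pyranone C5 and the carbinol carbon is cut. This is the convergent point: a coumarin half and a pyranone half of similar size. The forward step needs metalation at C5 without ring fragmentation or conjugate addition, and attack on the squarate carbonyl that lies next to the methoxy-bearing carbon.

11 back to 8 and 9. The vinylic C–O bond of the ether is cut, not the O–C2' bond. Addition–elimination at an sp2 carbon is insensitive to the crowding at C2' and leaves its configuration untouched. The problem shrinks to a monoprotected diol and a symmetrical C4 building block. The forward step must exchange one methoxy group only and must not let the silyl group wander from O1' to O2'.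

8 back to 7, 6 and 5. One O–Si bond (O2'), the C=CH2 bond and the remaining O–Si bonds are cut, which exposes a methyl ketone, the retron of an aldol reaction. The forward steps need a methylenation that does not epimerize the α-oxygenated centre and a desilylation that distinguishes two secondary silyl ethers.

5 back to 3 and 4. The C1'–C2' bond is cut. One catalytic step then sets both stereocentres in the anti relationship from an achiral aldehyde and an achiral ketone. The demand is reaction through the more substituted (E)-enamine on one face of the aldehyde.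

3 back to 2 and 1. The O–CH3 bond and the C8–CHO bond are cut, leading to a commercial phenol. The only demand is ortho-formylation at C8 and not at C6.

17 back to 16, then 14 and 15, then 13 and 12. In turn the C5–I bond, the C2–aryl bond, the O–CH3 bond and the C2–Br bond are cut. Each substituent is placed where the pyranone's own polarity directs it (enol ortho position, then the β-carbon for coupling, then the α-carbon for iodination). The critical demand is iodination at C5 in the presence of an electron-rich arene.

## Other disconnections considered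

Alternative 1: The cut is the C4–C4a bond of flavone ring C. In the forward direction the (E)-β-aryloxy-α-methoxycinnamic acid A2 would be activated with (CF3CO)2O, and the mixed anhydride would acylate the single ring CH of its aryloxy group to give the 7-benzyloxyflavone A1. Hydrogenolysis would free the 7-hydroxyl (A3), which must then be joined to C2' with inversion, for example by a Mitsunobu reaction with the syn-configured alcohol A4.
- In favour: intramolecular Friedel–Crafts acylation of electron-rich aryl ethers is dependable, and the position attacked is the only one available and is activated by its oxygen neighbours. On precedent for the ring closure itself this alternative is the better plan.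
- Against: ring A must be brought in as a pentasubstituted benzene with four differentiated oxygens, and A2 must have acid and aryloxy cis. Above all, the step does nothing for the bond that makes the target hard. The ether is deferred to the coupling of A3 (hydroxyl between two methoxy groups) with a secondary, allylic, β-silyloxy carbinol, where elimination and SN2' attack are expected to compete and where C2' depends on clean inversion.
- Comparison: structurally, the chosen plan forms the ether at an sp2 carbon with retention at C2'. Mechanistically, a polar acylation is better understood than an electrocyclic cascade with an untested 2π partner. In step economy the flavone core would cost about as many steps, with the weakest step at the very end.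

Alternative 2: The cut removes three bonds of the coumarin benzene ring (C8–C8a, C6–C7 and C4a–C8a). Cyclobutenone A7 would be heated with the methoxyalkyne A6, which already carries C1', C2', the isopropenyl group and the flavone ether. Opening to vinylketene, (2+2) addition to the ynol ether, 4π opening and 6π closure would give the 2-substituted 3-methoxyphenol A5.
- In favour: the polarity of the ynol ether fixes the regiochemistry, so the arene with the side chain between two oxygens forms without a regioisomer question. On this point it is the equal or the better of the chosen plan, whose Grignard step relies on a steric and electronic bias. Mechanistically it is a close relative (a ketene 4π/6π cascade).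
- Against: it constructs a ring that compound 1 supplies ready-made, and the lactone must still be added afterwards. A6 presupposes that the hindered ether and both stereocentres have already been made on a sensitive propargylic ynol ether. A7 is volatile and polymerizes, and the free 5-hydroxyl of A6 is exposed to the ketene.
- Comparison: the effort goes into the easy half of the molecule, and the step count would be clearly higher than the two steps from 1 to 3.

Alternative 3: The cut is the C4–C4a bond of the coumarin. The aryl propiolate A8, made from the phenol A5, would be treated with (Ph3P)AuCl and AgSbF6. The arene carbon para to the methoxy group attacks the activated alkyne terminus in a 6-endo hydroarylation and gives A9, the tert-butyldimethylsilyl ether of the target, one desilylation away from 24.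
- In favour: the reaction is catalytic, runs near room temperature and comes late, so the lactone would never have to face organomagnesium or alkoxide reagents. Only one ortho position is free. On mildness and on sparing the lactone it is better than the chosen plan.
- Against: A8 can only be reached through A5, so every liability of alternative 2 is inherited. The cationic gold catalyst can also activate the isopropenyl alkene, and the propiolate must be placed on one phenol in the presence of the chelated 5-hydroxyl.
- Comparison: like alternative 2 it spends its key step on the coumarin and leaves ring A and the ether unsolved. The chosen plan is shorter and addresses the difficult bond directly, at the price of a hotter and less tested key step.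

Key step: step 13

Remarks before the route
- Pyranone numbering used throughout: O1, C2 (aryl), C3 (OMe), C4 (C=O), C5, C6. The carbon called C5 here is the "pyran-3-yl" carbon in the substituent name of the cyclobutenones; closure in the key step occurs at C6.
- Atom mapping of the key step: in 19 the carbinol carbon lies next to the methoxy-bearing carbon and the side-chain ether is on the carbon α to the carbonyl. In 22 these become C5 (OH), C6 (OMe), C7 (OR) and C8 (OH, the former carbonyl), with (1'S,2'R) unchanged.
- The C1' protecting group is a triethylsilyl ether. It does not chelate magnesium toward the wrong carbonyl, it adds bulk on the side-chain side of the squarate, and it is removed under buffered acidic fluoride.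
- Assumption: the L-proline aldol of hydroxyacetone takes the same (3S,4S)-anti course with aldehyde 3 as it does with other aldehydes.

## Route

Step 1
Reactants: 1 umbelliferone (7-hydroxy-2H-chromen-2-one)
Product: 2 7-hydroxy-2-oxo-2H-chromene-8-carbaldehyde
Conditions: hexamethylenetetramine, CF3CO2H, 90 °C; aqueous acidic work-up
Reagents that add atoms: hexamethylenetetramine (C1N2CN3CN1CN(C2)C3); water (O)
Why: Duff ortho-formylation: the iminium electrophile released from hexamethylenetetramine in acid substitutes the position ortho to the phenol, which in 7-hydroxycoumarins is C8 (between OH and the ring oxygen). The formyl carbon comes from hexamethylenetetramine and the formyl oxygen from water in the hydrolysis of the benzylic iminium ion; no stereocentre is formed.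

Step 2
Reactants: 2 7-hydroxy-2-oxo-2H-chromene-8-carbaldehyde
Product: 3 7-methoxy-2-oxo-2H-chromene-8-carbaldehyde
Conditions: MeI, K2CO3, acetone, 50 °C
Reagents that add atoms: iodomethane (CI)
Why: Williamson ether synthesis on a phenol acidified by the ortho formyl group; the lactone is inert to carbonate in dry acetone.

Step 3
Reactants: 3 7-methoxy-2-oxo-2H-chromene-8-carbaldehyde; 4 hydroxyacetone (1-hydroxypropan-2-one)
Product: 5 (3S,4S)-3,4-dihydroxy-4-(7-methoxy-2-oxo-2H-chromen-8-yl)butan-2-one
Conditions: L-proline (30 mol %), 4 (excess), DMSO, rt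
Reagents that add atoms: none
Why: Proline-catalysed direct (enamine) aldol reaction of hydroxyacetone, a known route to anti-1,2-diols: the hydroxylated (E)-enamine of L-proline attacks the Re face of the aldehyde in the acid-organized chair-like transition state, which should set both centres as (3S,4S), anti. The aldehyde cannot enolize, so only the cross-aldol is possible.

Step 4
Reactants: 5 (3S,4S)-3,4-dihydroxy-4-(7-methoxy-2-oxo-2H-chromen-8-yl)butan-2-one
Product: 6 (3S,4S)-4-(7-methoxy-2-oxo-2H-chromen-8-yl)-3,4-bis(triethylsilyloxy)butan-2-one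
Conditions: Et3SiOTf (2.5 equiv), 2,6-lutidine, CH2Cl2, −78 to 0 °C
Reagents that add atoms: triethylsilyl trifluoromethanesulfonate (CC[Si](CC)(CC)OS(=O)(=O)C(F)(F)F)
Why: Silyl ether formation; the triflate is chosen because the benzylic hydroxyl is flanked by a 2,6-disubstituted arene, and capping both hydroxyls removes the retro-aldol and β-elimination pathways before the ketone is touched.

Step 5
Reactants: 6 (3S,4S)-4-(7-methoxy-2-oxo-2H-chromen-8-yl)-3,4-bis(triethylsilyloxy)butan-2-one
Product: 7 7-methoxy-8-[(1S,2R)-3-methyl-1,2-bis(triethylsilyloxy)but-3-en-1-yl]-2H-chromen-2-one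
Conditions: Zn, CH2Br2, TiCl4, THF/CH2Cl2, 0 °C to rt
Reagents that add atoms: dibromomethane (BrCBr)
Why: Takai–Lombardo methylenation: the non-basic zinc–titanium methylene reagent converts the methyl ketone into the 1,1-disubstituted alkene without enolizing the α-silyloxy centre and without attacking the lactone; the descriptor at C2' changes from S to R only because the priorities change.

Step 6
Reactants: 7 7-methoxy-8-[(1S,2R)-3-methyl-1,2-bis(triethylsilyloxy)but-3-en-1-yl]-2H-chromen-2-one
Product: 8 8-[(1S,2R)-2-hydroxy-3-methyl-1-(triethylsilyloxy)but-3-en-1-yl]-7-methoxy-2H-chromen-2-one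
Conditions: pyridinium p-toluenesulfonate (0.2 equiv), MeOH/CH2Cl2, 0 °C, stopped at partial conversion
Reagents that add atoms: none
Why: Acid-catalysed methanolysis of silyl ethers is governed by access to silicon: the O1' ether is shielded on both sides by the ortho methoxy group and the ring oxygen of the coumarin, so the allylic O2' ether should be cleaved first; recovered 7 is resubmitted and any doubly desilylated material can be silylated again under the conditions of step 4.

Step 7
Reactants: 8 8-[(1S,2R)-2-hydroxy-3-methyl-1-(triethylsilyloxy)but-3-en-1-yl]-7-methoxy-2H-chromen-2-one; 9 dimethyl squarate (3,4-dimethoxycyclobut-3-ene-1,2-dione)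
Product: 11 3-methoxy-4-{[(1S,2R)-1-(7-methoxy-2-oxo-2H-chromen-8-yl)-3-methyl-1-(triethylsilyloxy)but-3-en-2-yl]oxy}cyclobut-3-ene-1,2-dione, via lithium alkoxide 10 (not isolated)
Conditions: LiN(SiMe3)2 (1.0 equiv), THF, −78 °C; cannulated into 9 (3 equiv), THF, −78 to −30 °C; AcOH quench
Reagents that add atoms: none
Why: Alkoxide exchange on a squaric ester, an addition–elimination at the vinylogous ester carbon that does not involve C2' and so retains its configuration. The lithium counter-ion, low temperature and inverse addition into excess 9 are chosen to capture the alkoxide before the silyl group can migrate from O1' and to prevent a second exchange.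

Step 8
Reactants: 12 3-hydroxy-4H-pyran-4-one
Product: 13 2-bromo-3-hydroxy-4H-pyran-4-one
Conditions: N-bromosuccinimide, MeCN, 0 °C
Reagents that add atoms: N-bromosuccinimide (O=C1CCC(=O)N1Br)
Why: Electrophilic bromination of the enol: the hydroxyl activates its ortho carbon C2, as in the halogenation of kojic acid at the corresponding position.

Step 9
Reactants: 13 2-bromo-3-hydroxy-4H-pyran-4-one
Product: 14 2-bromo-3-methoxy-4H-pyran-4-one
Conditions: MeI, K2CO3, DMF, rt
Reagents that add atoms: iodomethane (CI)
Why: O-Methylation of the acidic enolic hydroxyl; methylation before the coupling keeps the free enol from interfering with palladium and base.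

Step 10
Reactants: 14 2-bromo-3-methoxy-4H-pyran-4-one; 15 3,4,5-trimethoxyphenylboronic acid
Product: 16 3-methoxy-2-(3,4,5-trimethoxyphenyl)-4H-pyran-4-one
Conditions: Pd(PPh3)4 (5 mol %), K3PO4, dioxane/H2O (10:1), 80 °C
Reagents that add atoms: none
Why: Suzuki–Miyaura coupling; the C2–Br bond is a vinylogous acyl bromide and undergoes oxidative addition readily, and the mild phosphate base with little water limits hydrolytic loss of bromide.

Step 11
Reactants: 16 3-methoxy-2-(3,4,5-trimethoxyphenyl)-4H-pyran-4-one
Product: 17 5-iodo-3-methoxy-2-(3,4,5-trimethoxyphenyl)-4H-pyran-4-one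
Conditions: I2 (0.6 equiv), (NH4)2Ce(NO3)6 (1.1 equiv), MeCN, 60 °C
Reagents that add atoms: iodine ([I][I])
Why: Oxidative α-iodination of a 4-pyranone with iodine and tetravalent cerium, the method used for C3 of chromones and flavones: C5 is the only unsubstituted α-carbon of the vinylogous ester, whereas the free positions of the trimethoxyphenyl ring are flanked by the pyranone and deactivated by conjugation with it.

Step 12
Reactants: 17 5-iodo-3-methoxy-2-(3,4,5-trimethoxyphenyl)-4H-pyran-4-one; 11 3-methoxy-4-{[(1S,2R)-1-(7-methoxy-2-oxo-2H-chromen-8-yl)-3-methyl-1-(triethylsilyloxy)but-3-en-2-yl]oxy}cyclobut-3-ene-1,2-dione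
Product: 19 4-hydroxy-3-methoxy-2-{[(1S,2R)-1-(7-methoxy-2-oxo-2H-chromen-8-yl)-3-methyl-1-(triethylsilyloxy)but-3-en-2-yl]oxy}-4-[5-methoxy-4-oxo-6-(3,4,5-trimethoxyphenyl)-4H-pyran-3-yl]cyclobut-2-en-1-one (both carbinol epimers), via pyranonylmagnesium chloride 18 (not isolated)
Conditions: 17 (1.3 equiv), iPrMgCl·LiCl (1.25 equiv), THF, −78 °C, 20 min; then 11, THF, −78 °C; aq NH4Cl; chromatography to remove any regioisomer
Reagents that add atoms: none
Why: Iodine–magnesium exchange on an electron-poor alkenyl iodide is faster at −78 °C than conjugate addition to the pyranone or fragmentation of 18, and the resulting Grignard reagent adds 1,2 to a squarate carbonyl as aryl and alkenyl metals do. Attack is expected at the carbonyl next to the methoxy-bearing carbon, because the bulky silyloxy-substituted secondary alkoxy group crowds the other carbonyl and, being the weaker π-donor, leaves its vinylogous partner (the desired one) the more electrophilic. The new carbinol centre is formed without control and is lost in step 13.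

Step 13
Reactants: 19 4-hydroxy-3-methoxy-2-{[(1S,2R)-1-(7-methoxy-2-oxo-2H-chromen-8-yl)-3-methyl-1-(triethylsilyloxy)but-3-en-2-yl]oxy}-4-[5-methoxy-4-oxo-6-(3,4,5-trimethoxyphenyl)-4H-pyran-3-yl]cyclobut-2-en-1-one
Product: 22 5,8-dihydroxy-3,6-dimethoxy-7-{[(1S,2R)-1-(7-methoxy-2-oxo-2H-chromen-8-yl)-3-methyl-1-(triethylsilyloxy)but-3-en-2-yl]oxy}-2-(3,4,5-trimethoxyphenyl)-4H-chromen-4-one, via dienylketene 20 (not isolated), via cyclohexadienone 21 (not isolated)
Conditions: toluene (degassed, 0.01 M), 110 °C, argon
Reagents that add atoms: none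
Why: Heating opens the cyclobutenone of 19 at its C1–C4 bond by a thermal conrotatory 4π electrocyclic reaction; the hydroxyl on C4, a π-donor, rotates outward, which places the pyranonyl group inside, cis to the ketene, in the (3Z)-dienylketene 20. The ketene carbon, the C3=C4 bond and the pyranone C5=C6 bond then close by a thermal disrotatory 6π electrocyclization in which the ketene carbon bonds to pyranone C6; this single new bond becomes C8–C8a and closes the six-membered ring A as dienone 21. Enolization of 21 with loss of the hydrogen on the former pyranone C6 aromatizes ring A to the 5,8-hydroquinone 22, which drives the sequence. The closest known reaction type is the thermal ring expansion of squarate-derived 4-aryl-, 4-heteroaryl- and 4-alkenyl-4-hydroxycyclobutenones to hydroquinones (Moore rearrangement); the enol-ether-like C5=C6 bond of the pyranone, which has little aromatic stabilization to lose, takes the place of the alkenyl or furyl partner. No stereocentre is created: the carbinol centre of 19 and C8a of 21 both end as sp2 carbons, and C1' and C2' are remote from every bond change. Two selectivities are needed: torquoselectivity, secured by the donor hydroxyl on C4, and site selectivity of closure, secured because C6 is the only sp2 CH next to the point of attachment (the other neighbour is the C4 carbonyl carbon). The positions of the 6-methoxy group and the 7-ether were fixed in step 12, and the O1' silyl ether keeps the side-chain oxygen from adding to the ketene.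

Step 14
Reactants: 22 5,8-dihydroxy-3,6-dimethoxy-7-{[(1S,2R)-1-(7-methoxy-2-oxo-2H-chromen-8-yl)-3-methyl-1-(triethylsilyloxy)but-3-en-2-yl]oxy}-2-(3,4,5-trimethoxyphenyl)-4H-chromen-4-one
Product: 23 5-hydroxy-3,6,8-trimethoxy-7-{[(1S,2R)-1-(7-methoxy-2-oxo-2H-chromen-8-yl)-3-methyl-1-(triethylsilyloxy)but-3-en-2-yl]oxy}-2-(3,4,5-trimethoxyphenyl)-4H-chromen-4-one
Conditions: MeI (1.5 equiv), K2CO3, acetone (degassed), rt, argon, used directly on crude 22
Reagents that add atoms: iodomethane (CI)
Why: Chemoselective phenol methylation as practised with 5-hydroxyflavones: the 5-hydroxyl is locked in a hydrogen bond to the C4 carbonyl and stays untouched under mild carbonate conditions, while the free 8-hydroxyl is alkylated; exclusion of air protects the hydroquinone until it is capped.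

Step 15
Reactants: 23 5-hydroxy-3,6,8-trimethoxy-7-{[(1S,2R)-1-(7-methoxy-2-oxo-2H-chromen-8-yl)-3-methyl-1-(triethylsilyloxy)but-3-en-2-yl]oxy}-2-(3,4,5-trimethoxyphenyl)-4H-chromen-4-one
Product: 24 5-hydroxy-7-{[(1S,2R)-1-hydroxy-1-(7-methoxy-2-oxo-2H-chromen-8-yl)-3-methylbut-3-en-2-yl]oxy}-3,6,8-trimethoxy-2-(3,4,5-trimethoxyphenyl)-4H-chromen-4-one (CNP0323473.1)
Conditions: HF·pyridine, pyridine/THF, 0 °C
Reagents that add atoms: none
Why: Fluoride-mediated cleavage of a triethylsilyl ether under buffered, weakly acidic conditions; no C1' alkoxide is formed, so the neighbouring aryloxide cannot be displaced, and the medium is too mild to ionize the benzylic alcohol or open the lactone.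

## Compound list

1 | umbelliferone (7-hydroxy-2H-chromen-2-one) | O=c1ccc2ccc(O)cc2o1 | starting material
2 | 7-hydroxy-2-oxo-2H-chromene-8-carbaldehyde | O=Cc1c(O)ccc2ccc(=O)oc12 | intermediate
3 | 7-methoxy-2-oxo-2H-chromene-8-carbaldehyde | COc1ccc2ccc(=O)oc2c1C=O | intermediate
4 | hydroxyacetone (1-hydroxypropan-2-one) | CC(=O)CO | starting material
5 | (3S,4S)-3,4-dihydroxy-4-(7-methoxy-2-oxo-2H-chromen-8-yl)butan-2-one | CC(=O)[C@@H](O)[C@@H](O)c1c(OC)ccc2ccc(=O)oc12 | intermediate
6 | (3S,4S)-4-(7-methoxy-2-oxo-2H-chromen-8-yl)-3,4-bis(triethylsilyloxy)butan-2-one | CC(=O)[C@@H](O[Si](CC)(CC)CC)[C@@H](O[Si](CC)(CC)CC)c1c(OC)ccc2ccc(=O)oc12 | intermediate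
7 | 7-methoxy-8-[(1S,2R)-3-methyl-1,2-bis(triethylsilyloxy)but-3-en-1-yl]-2H-chromen-2-one | C=C(C)[C@@H](O[Si](CC)(CC)CC)[C@@H](O[Si](CC)(CC)CC)c1c(OC)ccc2ccc(=O)oc12 | intermediate
8 | 8-[(1S,2R)-2-hydroxy-3-methyl-1-(triethylsilyloxy)but-3-en-1-yl]-7-methoxy-2H-chromen-2-one | C=C(C)[C@@H](O)[C@@H](O[Si](CC)(CC)CC)c1c(OC)ccc2ccc(=O)oc12 | intermediate
9 | dimethyl squarate (3,4-dimethoxycyclobut-3-ene-1,2-dione) | COC1=C(OC)C(=O)C1=O | starting material
10 | lithium (1S,2R)-1-(7-methoxy-2-oxo-2H-chromen-8-yl)-3-methyl-1-(triethylsilyloxy)but-3-en-2-olate | C=C(C)[C@@H]([O-])[C@@H](O[Si](CC)(CC)CC)c1c(OC)ccc2ccc(=O)oc12.[Li+] | intermediate (not isolated)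
11 | 3-methoxy-4-{[(1S,2R)-1-(7-methoxy-2-oxo-2H-chromen-8-yl)-3-methyl-1-(triethylsilyloxy)but-3-en-2-yl]oxy}cyclobut-3-ene-1,2-dione | C=C(C)[C@@H](OC1=C(OC)C(=O)C1=O)[C@@H](O[Si](CC)(CC)CC)c1c(OC)ccc2ccc(=O)oc12 | intermediate
12 | 3-hydroxy-4H-pyran-4-one | O=c1ccocc1O | starting material
13 | 2-bromo-3-hydroxy-4H-pyran-4-one | Oc1c(Br)occc1=O | intermediate
14 | 2-bromo-3-methoxy-4H-pyran-4-one | COc1c(Br)occc1=O | intermediate
15 | 3,4,5-trimethoxyphenylboronic acid | COc1cc(B(O)O)cc(OC)c1OC | starting material
16 | 3-methoxy-2-(3,4,5-trimethoxyphenyl)-4H-pyran-4-one | COc1c(-c2cc(OC)c(OC)c(OC)c2)occc1=O | intermediate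
17 | 5-iodo-3-methoxy-2-(3,4,5-trimethoxyphenyl)-4H-pyran-4-one | COc1c(-c2cc(OC)c(OC)c(OC)c2)occ(I)c1=O | intermediate
18 | chlorido[5-methoxy-4-oxo-6-(3,4,5-trimethoxyphenyl)-4H-pyran-3-yl]magnesium (LiCl complex) | COc1c(-c2cc(OC)c(OC)c(OC)c2)occ([Mg]Cl)c1=O | intermediate (not isolated)
19 | 4-hydroxy-3-methoxy-2-{[(1S,2R)-1-(7-methoxy-2-oxo-2H-chromen-8-yl)-3-methyl-1-(triethylsilyloxy)but-3-en-2-yl]oxy}-4-[5-methoxy-4-oxo-6-(3,4,5-trimethoxyphenyl)-4H-pyran-3-yl]cyclobut-2-en-1-one (either configuration at C4 of the cyclobutenone) | C=C(C)[C@@H](OC1=C(OC)C(O)(c2coc(-c3cc(OC)c(OC)c(OC)c3)c(OC)c2=O)C1=O)[C@@H](O[Si](CC)(CC)CC)c1c(OC)ccc2ccc(=O)oc12 | intermediate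
20 | (3Z)-4-hydroxy-3-methoxy-2-{[(1S,2R)-1-(7-methoxy-2-oxo-2H-chromen-8-yl)-3-methyl-1-(triethylsilyloxy)but-3-en-2-yl]oxy}-4-[5-methoxy-4-oxo-6-(3,4,5-trimethoxyphenyl)-4H-pyran-3-yl]buta-1,3-dien-1-one (dienylketene) | C=C(C)[C@@H](OC(=C=O)/C(OC)=C(/O)c1coc(-c2cc(OC)c(OC)c(OC)c2)c(OC)c1=O)[C@@H](O[Si](CC)(CC)CC)c1c(OC)ccc2ccc(=O)oc12 | intermediate (not isolated)
21 | 5-hydroxy-3,6-dimethoxy-7-{[(1S,2R)-1-(7-methoxy-2-oxo-2H-chromen-8-yl)-3-methyl-1-(triethylsilyloxy)but-3-en-2-yl]oxy}-2-(3,4,5-trimethoxyphenyl)-8aH-chromene-4,8-dione (either configuration at C8a) | C=C(C)[C@@H](OC1=C(OC)C(O)=C2C(=O)C(OC)=C(-c3cc(OC)c(OC)c(OC)c3)OC2C1=O)[C@@H](O[Si](CC)(CC)CC)c1c(OC)ccc2ccc(=O)oc12 | intermediate (not isolated)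
22 | 5,8-dihydroxy-3,6-dimethoxy-7-{[(1S,2R)-1-(7-methoxy-2-oxo-2H-chromen-8-yl)-3-methyl-1-(triethylsilyloxy)but-3-en-2-yl]oxy}-2-(3,4,5-trimethoxyphenyl)-4H-chromen-4-one | C=C(C)[C@@H](Oc1c(OC)c(O)c2c(=O)c(OC)c(-c3cc(OC)c(OC)c(OC)c3)oc2c1O)[C@@H](O[Si](CC)(CC)CC)c1c(OC)ccc2ccc(=O)oc12 | intermediate
23 | 5-hydroxy-3,6,8-trimethoxy-7-{[(1S,2R)-1-(7-methoxy-2-oxo-2H-chromen-8-yl)-3-methyl-1-(triethylsilyloxy)but-3-en-2-yl]oxy}-2-(3,4,5-trimethoxyphenyl)-4H-chromen-4-one | C=C(C)[C@@H](Oc1c(OC)c(O)c2c(=O)c(OC)c(-c3cc(OC)c(OC)c(OC)c3)oc2c1OC)[C@@H](O[Si](CC)(CC)CC)c1c(OC)ccc2ccc(=O)oc12 | intermediate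
24 | 5-hydroxy-7-{[(1S,2R)-1-hydroxy-1-(7-methoxy-2-oxo-2H-chromen-8-yl)-3-methylbut-3-en-2-yl]oxy}-3,6,8-trimethoxy-2-(3,4,5-trimethoxyphenyl)-4H-chromen-4-one | C=C(C)[C@@H](Oc1c(OC)c(O)c2c(=O)c(OC)c(-c3cc(OC)c(OC)c(OC)c3)oc2c1OC)[C@@H](O)c1c(OC)ccc2ccc(=O)oc12 | target

## Step count and least certain steps

Total: 15 steps. Longest linear sequence: 11 steps (steps 1–7 and 12–15, from 1); the pyranone branch (steps 8–11) joins at step 12.

Step 13 (key step). The ketene 20 forms reversibly and may be diverted before it closes. Closure onto the acceptor-substituted pyranone alkene should be slower than onto a simple alkenyl group, which gives time for inward rotation of the hydroxyl with lactonization to a furanone, and the electron-rich hydroquinone may be lost by air oxidation to the quinone during handling. Fallback, from 19 and returning at 24: the tertiary hydroxyl of 19 would be capped with Et3SiOTf and 2,6-lutidine to give the 4-(triethylsilyloxy)cyclobutenone F1. A silyloxy group is still an outward-rotating donor but cannot add to the ketene, and thermolysis of O-protected cyclobutenones of this kind is known to give monoprotected hydroquinones. Heating in toluene should give the 8-hydroxy-5-(triethylsilyloxy)flavone F2, which is far less prone to oxidation to a quinone. Methylation with MeI and K2CO3 would give the 8-methyl ether F3, and HF·pyridine would remove both silyl groups to reach 24.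

Step 12. The most likely failure is attack on the wrong squarate carbonyl, since both are vinylogous ester carbonyls and the bias is only steric and weakly electronic; warming 18 would in addition risk ring fragmentation. Fallback, from 8 and returning at 19: two equivalents of 8 with 3,4-dichlorocyclobut-3-ene-1,2-dione and pyridine would give the symmetrical bis-ether F4, to which 18 adds without any regiochemical question to give the adduct F5. Catalytic NaOMe in MeOH/THF at −40 °C would then exchange only the alkoxy group on the β-carbon of the enone (C3, next to the carbinol) by addition–elimination, the α-alkoxy group being inert. This gives 19 regiospecifically and releases one equivalent of 8 for re-use.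

Step 7. The silyl group may migrate from O1' to the neighbouring alkoxide before capture, and the exchange may stall or go twice because it is reversible and liberates methoxide. Fallback, from 8 and returning at 11: 8 would be treated with one equivalent of 3,4-dichlorocyclobut-3-ene-1,2-dione and 2,6-lutidine at −40 °C. The neutral alcohol reacts irreversibly with this vinylogous acid chloride to give the chloro ester F6, and methanol with Et3N would then replace the second chloride to give 11. No alkoxide is formed at any point.

Step 3. Diastereo- and enantiocontrol may be poor and conversion slow, because an ortho-disubstituted aromatic aldehyde is a hindered acceptor for which the syn pathway competes more than with branched aliphatic aldehydes. Fallback, from 3 and returning at 8 (steps 3 to 6 are bypassed): 2-methylprop-1-enylmagnesium bromide at −78 °C would give the racemic allylic alcohol F7. Sharpless kinetic resolution (Ti(OiPr)4, L-(+)-diisopropyl tartrate, tBuOOH (0.6 equiv), 4 Å sieves, −20 °C) should epoxidize the (R)-enantiomer to the erythro epoxy alcohol F8. At most half of the material is used, the cis-methyl group of the trisubstituted alkene is expected to lower the rate ratio so the epoxide would be collected at modest conversion, and the slow enantiomer can be recycled by oxidation and reduction. Et3SiCl and imidazole would give the silyl ether F9, and diethylaluminium 2,2,6,6-tetramethylpiperidide in toluene at 0 °C would isomerize the trisubstituted epoxide to the allylic alcohol 8 with the C2'–O bond intact. In this sequence the silyl group is introduced while only one hydroxyl exists.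

Step 6. The rate difference between the two triethylsilyl ethers may be too small, so that the wrong group or both are lost. Fallback, from 3 and returning at 8: the aldol would be run with 1-[(4-methoxybenzyl)oxy]propan-2-one F10 (from 4-methoxybenzyl alcohol and chloroacetone) in place of 4, giving the O2'-protected aldol F11. Et3SiOTf would give the silyl ether F12, Takai–Lombardo methylenation the alkene F13, and DDQ in wet CH2Cl2 at pH 7 would remove the 4-methoxybenzyl group to give 8. The two oxygens are then distinguished from the start.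

Step 11. The trimethoxyphenyl ring may be iodinated or oxidized by tetravalent cerium in competition with C5. Fallback, from 14 and returning at 17: the halogen would be placed before the arene is present. Bromine would add across the C5=C6 bond of 14 to give the trans-dibromide adduct F14, from which Et3N in the same flask removes HBr to give 2,5-dibromo-3-methoxy-4H-pyran-4-one F15. Suzuki coupling with one equivalent of 15 should occur at the β-bromide (C2), as with other β,α-dihalo enones, to give 5-bromo-3-methoxy-2-(3,4,5-trimethoxyphenyl)-4H-pyran-4-one F16. Copper-catalysed halogen exchange (NaI, catalytic CuI, trans-N,N'-dimethylcyclohexane-1,2-diamine, dioxane, 110 °C) would convert F16 into 17.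

## Further compounds

F1 | step 13 | 3-methoxy-2-{[(1S,2R)-1-(7-methoxy-2-oxo-2H-chromen-8-yl)-3-methyl-1-(triethylsilyloxy)but-3-en-2-yl]oxy}-4-[5-methoxy-4-oxo-6-(3,4,5-trimethoxyphenyl)-4H-pyran-3-yl]-4-(triethylsilyloxy)cyclobut-2-en-1-one | C=C(C)[C@@H](OC1=C(OC)C(O[Si](CC)(CC)CC)(c2coc(-c3cc(OC)c(OC)c(OC)c3)c(OC)c2=O)C1=O)[C@@H](O[Si](CC)(CC)CC)c1c(OC)ccc2ccc(=O)oc12
F2 | step 13 | 8-hydroxy-3,6-dimethoxy-7-{[(1S,2R)-1-(7-methoxy-2-oxo-2H-chromen-8-yl)-3-methyl-1-(triethylsilyloxy)but-3-en-2-yl]oxy}-5-(triethylsilyloxy)-2-(3,4,5-trimethoxyphenyl)-4H-chromen-4-one | C=C(C)[C@@H](Oc1c(OC)c(O[Si](CC)(CC)CC)c2c(=O)c(OC)c(-c3cc(OC)c(OC)c(OC)c3)oc2c1O)[C@@H](O[Si](CC)(CC)CC)c1c(OC)ccc2ccc(=O)oc12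
F3 | step 13 | 3,6,8-trimethoxy-7-{[(1S,2R)-1-(7-methoxy-2-oxo-2H-chromen-8-yl)-3-methyl-1-(triethylsilyloxy)but-3-en-2-yl]oxy}-5-(triethylsilyloxy)-2-(3,4,5-trimethoxyphenyl)-4H-chromen-4-one | C=C(C)[C@@H](Oc1c(OC)c(O[Si](CC)(CC)CC)c2c(=O)c(OC)c(-c3cc(OC)c(OC)c(OC)c3)oc2c1OC)[C@@H](O[Si](CC)(CC)CC)c1c(OC)ccc2ccc(=O)oc12
F4 | step 12 | 3,4-bis{[(1S,2R)-1-(7-methoxy-2-oxo-2H-chromen-8-yl)-3-methyl-1-(triethylsilyloxy)but-3-en-2-yl]oxy}cyclobut-3-ene-1,2-dione | C=C(C)[C@@H](OC1=C(O[C@H](C(C)=C)[C@@H](O[Si](CC)(CC)CC)c2c(OC)ccc3ccc(=O)oc23)C(=O)C1=O)[C@@H](O[Si](CC)(CC)CC)c1c(OC)ccc2ccc(=O)oc12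
F5 | step 12 | 4-hydroxy-2,3-bis{[(1S,2R)-1-(7-methoxy-2-oxo-2H-chromen-8-yl)-3-methyl-1-(triethylsilyloxy)but-3-en-2-yl]oxy}-4-[5-methoxy-4-oxo-6-(3,4,5-trimethoxyphenyl)-4H-pyran-3-yl]cyclobut-2-en-1-one | C=C(C)[C@@H](OC1=C(O[C@H](C(C)=C)[C@@H](O[Si](CC)(CC)CC)c2c(OC)ccc3ccc(=O)oc23)C(O)(c2coc(-c3cc(OC)c(OC)c(OC)c3)c(OC)c2=O)C1=O)[C@@H](O[Si](CC)(CC)CC)c1c(OC)ccc2ccc(=O)oc12
F6 | step 7 | 3-chloro-4-{[(1S,2R)-1-(7-methoxy-2-oxo-2H-chromen-8-yl)-3-methyl-1-(triethylsilyloxy)but-3-en-2-yl]oxy}cyclobut-3-ene-1,2-dione | C=C(C)[C@@H](OC1=C(Cl)C(=O)C1=O)[C@@H](O[Si](CC)(CC)CC)c1c(OC)ccc2ccc(=O)oc12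
F7 | step 3 | (±)-8-(1-hydroxy-3-methylbut-2-en-1-yl)-7-methoxy-2H-chromen-2-one | CC(C)=CC(O)c1c(OC)ccc2ccc(=O)oc12
F8 | step 3 | 8-{(S)-[(2S)-3,3-dimethyloxiran-2-yl](hydroxy)methyl}-7-methoxy-2H-chromen-2-one | CC1(C)O[C@H]1[C@@H](O)c1c(OC)ccc2ccc(=O)oc12
F9 | step 3 | 8-{(S)-[(2S)-3,3-dimethyloxiran-2-yl](triethylsilyloxy)methyl}-7-methoxy-2H-chromen-2-one | CC1(C)O[C@H]1[C@@H](O[Si](CC)(CC)CC)c1c(OC)ccc2ccc(=O)oc12
F10 | step 6 | 1-[(4-methoxybenzyl)oxy]propan-2-one | COc1ccc(COCC(C)=O)cc1
F11 | step 6 | (3S,4S)-4-hydroxy-3-[(4-methoxybenzyl)oxy]-4-(7-methoxy-2-oxo-2H-chromen-8-yl)butan-2-one | CC(=O)[C@@H](OCc1ccc(OC)cc1)[C@@H](O)c1c(OC)ccc2ccc(=O)oc12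
F12 | step 6 | (3S,4S)-3-[(4-methoxybenzyl)oxy]-4-(7-methoxy-2-oxo-2H-chromen-8-yl)-4-(triethylsilyloxy)butan-2-one | CC(=O)[C@@H](OCc1ccc(OC)cc1)[C@@H](O[Si](CC)(CC)CC)c1c(OC)ccc2ccc(=O)oc12
F13 | step 6 | 7-methoxy-8-{(1S,2R)-2-[(4-methoxybenzyl)oxy]-3-methyl-1-(triethylsilyloxy)but-3-en-1-yl}-2H-chromen-2-one | C=C(C)[C@@H](OCc1ccc(OC)cc1)[C@@H](O[Si](CC)(CC)CC)c1c(OC)ccc2ccc(=O)oc12
F14 | step 11 | trans-2,5,6-tribromo-3-methoxy-5,6-dihydro-4H-pyran-4-one (racemic; one enantiomer drawn) | COC1=C(Br)O[C@H](Br)[C@@H](Br)C1=O
F15 | step 11 | 2,5-dibromo-3-methoxy-4H-pyran-4-one | COc1c(Br)occ(Br)c1=O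
F16 | step 11 | 5-bromo-3-methoxy-2-(3,4,5-trimethoxyphenyl)-4H-pyran-4-one | COc1c(-c2cc(OC)c(OC)c(OC)c2)occ(Br)c1=O
A1 | alternative 1 | 7-(benzyloxy)-5-hydroxy-3,6,8-trimethoxy-2-(3,4,5-trimethoxyphenyl)-4H-chromen-4-one | COc1c(-c2cc(OC)c(OC)c(OC)c2)oc2c(OC)c(OCc3ccccc3)c(OC)c(O)c2c1=O
A2 | alternative 1 | (E)-3-[3-(benzyloxy)-5-hydroxy-2,4-dimethoxyphenoxy]-2-methoxy-3-(3,4,5-trimethoxyphenyl)prop-2-enoic acid | OC(=O)/C(OC)=C(\Oc1cc(O)c(OC)c(OCc2ccccc2)c1OC)c1cc(OC)c(OC)c(OC)c1
A3 | alternative 1 | 5,7-dihydroxy-3,6,8-trimethoxy-2-(3,4,5-trimethoxyphenyl)-4H-chromen-4-one | COc1c(-c2cc(OC)c(OC)c(OC)c2)oc2c(OC)c(O)c(OC)c(O)c2c1=O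
A4 | alternative 1 | 8-[(1S,2S)-2-hydroxy-3-methyl-1-(triethylsilyloxy)but-3-en-1-yl]-7-methoxy-2H-chromen-2-one | C=C(C)[C@H](O)[C@@H](O[Si](CC)(CC)CC)c1c(OC)ccc2ccc(=O)oc12
A5 | alternative 2 | 7-{[(1S,2R)-1-[tert-butyl(dimethyl)silyl]oxy-1-(2-hydroxy-6-methoxyphenyl)-3-methylbut-3-en-2-yl]oxy}-5-hydroxy-3,6,8-trimethoxy-2-(3,4,5-trimethoxyphenyl)-4H-chromen-4-one | C=C(C)[C@@H](Oc1c(OC)c(O)c2c(=O)c(OC)c(-c3cc(OC)c(OC)c(OC)c3)oc2c1OC)[C@@H](O[Si](C)(C)C(C)(C)C)c1c(OC)cccc1O
A6 | alternative 2 | 7-{[(3R,4S)-4-[tert-butyl(dimethyl)silyl]oxy-6-methoxy-2-methylhex-1-en-5-yn-3-yl]oxy}-5-hydroxy-3,6,8-trimethoxy-2-(3,4,5-trimethoxyphenyl)-4H-chromen-4-one | C=C(C)[C@@H](Oc1c(OC)c(O)c2c(=O)c(OC)c(-c3cc(OC)c(OC)c(OC)c3)oc2c1OC)[C@@H](O[Si](C)(C)C(C)(C)C)C#COC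
A7 | alternative 2 | cyclobut-2-en-1-one | O=C1C=CC1
A8 | alternative 3 | 2-{(1S,2R)-1-[tert-butyl(dimethyl)silyl]oxy-2-[(5-hydroxy-3,6,8-trimethoxy-4-oxo-2-(3,4,5-trimethoxyphenyl)-4H-chromen-7-yl)oxy]-3-methylbut-3-en-1-yl}-3-methoxyphenyl prop-2-ynoate | C=C(C)[C@@H](Oc1c(OC)c(O)c2c(=O)c(OC)c(-c3cc(OC)c(OC)c(OC)c3)oc2c1OC)[C@@H](O[Si](C)(C)C(C)(C)C)c1c(OC)cccc1OC(=O)C#C
A9 | alternative 3 | 7-{[(1S,2R)-1-[tert-butyl(dimethyl)silyl]oxy-1-(7-methoxy-2-oxo-2H-chromen-8-yl)-3-methylbut-3-en-2-yl]oxy}-5-hydroxy-3,6,8-trimethoxy-2-(3,4,5-trimethoxyphenyl)-4H-chromen-4-one | C=C(C)[C@@H](Oc1c(OC)c(O)c2c(=O)c(OC)c(-c3cc(OC)c(OC)c(OC)c3)oc2c1OC)[C@@H](O[Si](C)(C)C(C)(C)C)c1c(OC)ccc2ccc(=O)oc12
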